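Compound numbers 1–31 are fixed by the steps below and listed with SMILES after step 21. Atom numbers are those of the target: ring A = C1, C2, C3, C4, C5, C10; ring B = C5 to C10; C17 is the methyl on C8, C20 the methyl on C9, C18 the methyl and C19 the ester carbon on C4, C11–C15 the chain, C16 the methyl on C13.

## Analysis of the target

Target 31 is a halimane-type bicycle: a cyclohexene ring A (alkene C1=C10) fused along C5–C10 to a cyclohexane ring B. C4 carries a methyl group and a methyl ester, C8 a methyl group, and C9 a methyl group plus the chain C11–C15, which ends in a trisubstituted 2,3-epoxy alcohol. There are four ring stereocentres (4S, 5R, 8R, 9S), two of them quaternary, and two chain stereocentres (13S, 14S). H5, the C18 methyl, C17 and C20 lie on one face of the bicycle; the ester and the chain lie on the other. The epoxy alcohol is the fragile group (acid opens it, base invites Payne migration) and must come last, and the C1=C10 alkene rules out late ozonolysis or hydrogenation. The hindered C19 ester is robust. The difficulty is two quaternary stereocentres, each next to a tertiary one, in a ring with no resident group to direct them, and C9 carries a methyl and a CH2 chain that a reagent can hardly tell apart. The strategy rests on C17 and C20 being cis on the adjacent ring atoms C8 and C9: they can be the two sp2 carbons of a cyclobutene fused to ring B, which an enone and acetylene give on irradiation.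

## Retrosynthetic reasoning

**Epoxide.** The C13–O and C14–O bonds of 31 are cut first, giving the E allylic alcohol 30. The two chain stereocentres are remote from the ring and are best set by a reagent; the primary hydroxyl is the handle for a Sharpless epoxidation that ignores the C1=C10 alkene.

**Chain alkene.** The C13=C14 bond of 30 is cut by way of enoate 29 back to methyl ketone 28. C14 and C15 come from a phosphonate olefination, and the forward reduction must spare the hindered C19 ester. This leaves C13 as a ketone, which can be carried as a ketal through the whole ring construction.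

**Ester and ketone.** Compound 28 is the methyl ester of keto acid 27. The acid is what the ring-A-forming rearrangement delivers, and its acidic work-up can free the ketone at the same time.

**Ring A.** In 27 the C4–C5 bond is cut with transposition of the alkene from C1=C10 to C10=C5 and reconnection of C19–O to C1, which leads to δ-lactone 24. Forward, the lactone silyl ketene acetal 25 can rearrange only through a boat-like transition state. One carbinol centre (C1) therefore dictates both C4 and C5, and ring A closes with the alkene in the right place. No other cut of ring A creates the quaternary C4 and the adjacent C5 in one stereospecific event.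

**Lactone.** The saturated lactone 24 comes from the unsaturated lactone 22 by conjugate reduction. Compound 22 is cut at C3=C4 (ring-closing metathesis) and at the ester C–O bond to give methacrylate 21 and alcohol 20. C4 needs no control at this stage because it becomes trigonal again in 25.

**C1.** The C1–C2 bond of 20 is cut to enal 18; a reagent-controlled allylboration must set C1 as R. The C1–C10 bond is then cut through enol triflate 17 to ketone 15. Ketone 15 can enolise only towards C5, so the position of the alkene is unambiguous.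

**The two methyl groups.** In 15 the methyls C17 and C20 are traced back through benzyl ether 13, diiodide 12 and diol 11, and the C17–C20 bond is reconnected to give cyclobutene 9. During this unmasking C10 is held as a benzyl-protected alcohol (8, 9, 13, 14). A C10 ketone would be reduced in the ozonide work-up, and an sp2 C10 next to a C20 radical would invite a 1,2-shift.

**Key disconnection.** Cyclobutene ketone 7 is cut at C8–C17 and C9–C20 to enone 5 and acetylene 6. Both stereocentres of ring B are made here, and their relative configuration is enforced by the cis fusion of the four-membered ring. Only the absolute sense is left to a chiral Lewis acid. The chain carbons C11–C13 and C16 are already in place.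

**Photosubstrate.** Enone 5 is cut at C9–C11 to iodoenone 2 and the alkylborane 4 made from vinyl dioxolane 3. Iodoenone 2 comes from cyclohexenone 1. These two reliable steps leave the risk of the route in the photocycloaddition.

## Alternatives that were turned down

**Alternative 1:** Ring B is cut at C8–C9 and C5–C6, giving keto ester A1 and enal A2. Forward, a diarylprolinol silyl ether with a carboxylic acid co-catalyst activates A2 as its iminium ion. A1 adds through C9 to C8, and the acetyl methyl condenses with the aldehyde to give enone A3.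
- For: one step from two cheap compounds; face control at C8 by this catalyst class is well established; C20 and the C10 carbonyl arrive in place. On step count to ring B and on reliance on established catalysis it is clearly stronger than the chosen route, which needs ten steps to reach ketone 15.
- Against: C9 is formed from a prochiral enol whose two faces differ only as acetyl against ester, so the C8/C9 relationship is not enforced by structure. C11 arrives as an ester on a quaternary carbon, so four more chain carbons must be grown from a neopentyl position. The C5=C6 alkene must be removed before ring A can be built.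
- Comparison: the chosen strategy pays in steps but obtains the cis relationship as a geometric necessity and brings C11–C13 with it.

**Alternative 2:** Ring A is cut at C4–C5 with alkene transposition, leading from acid A5 back to δ-lactone A4. Forward, the lactone is converted into its silyl ketene acetal and heated.
- For: complete transfer of chirality from C1 to C4 and C5 through an enforced boat, and a known reaction class. On ring A this alternative is exactly as strong as the chosen route, which uses the same rearrangement in step 17. Its chain is already at the allylic-ether stage, so it avoids the late ester-selective reduction of step 20.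
- Against: as the governing idea it presupposes ring B with C8 and C9 set and says nothing about how, and it places the decisive risk at the end on precious material.
- Comparison: the chosen strategy supplies what is missing, an early solution for the vicinal C8/C9 pair, and then uses this rearrangement as a supporting step.

**Alternative 3:** The C9–C20 bond is cut by way of a cyclopropane: allylic alcohol A6 with a tetrasubstituted C9=C10 alkene gives cyclopropane A7. Forward, a hydroxyl-directed zinc-carbenoid (Simmons–Smith) cyclopropanation is followed by later cleavage of C10–C20.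
- For: directed cyclopropanation is among the most dependable ways to bring a carbon to a hindered alkene face, and it needs neither photochemistry nor a new catalytic system. On reliability of the key step it is stronger.
- Against: it installs only one of the two methyls, so C8 must be set beforehand and the tetrasubstituted alkene made with C4, C5 and C1 in place. The ring opening is poorly defined. Ionisation or radical generation at C1 prefers to break C9–C10 (tertiary centre) over C10–C20 (primary centre), and reductive opening after oxidation at C1 leaves the C1=C10 alkene to be reinstalled without regiocontrol.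
- Comparison: in the chosen route the temporary ring delivers both methyl carbons at once and its removal by ozonolysis can only cut C17–C20.

Key step: step 3

Remarks on the chemistry:
- C10 in 8–14 and C4 in 24 are carried as mixtures of epimers, because both centres become trigonal later (steps 10 and 17). Their SMILES leave these centres open, as does the SMILES of ozonide 10 for its two acetal carbons.
- Compound 3 and the allylborane of step 13 are taken as purchasable.
- Alkoxides that exist only until aqueous work-up, radicals and catalyst-bound species are not numbered.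

## Route

Step 1
Reactants: 1 cyclohex-2-en-1-one
Product: 2 2-iodocyclohex-2-en-1-one
Conditions: I2, pyridine, CH2Cl2, 0 → 23 °C
Reagents that add atoms: iodine, II
Why: α-Iodination of an enone by conjugate addition of pyridine, iodination of the enolate and elimination (Baylis–Hillman-type addition–elimination); it provides the vinyl iodide for coupling at the future C9.

Step 2
Reactants: 3 2-methyl-2-vinyl-1,3-dioxolane; 2 2-iodocyclohex-2-en-1-one
Product: 5 2-[2-(2-methyl-1,3-dioxolan-2-yl)ethyl]cyclohex-2-en-1-one, via alkylborane 4 (not isolated)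
Conditions: 9-BBN, THF, 23 °C; then 2, PdCl2(dppf) (3 mol %), AsPh3, Cs2CO3, DMF/THF/H2O, 23 °C
Reagents that add atoms: none
Why: Anti-Markovnikov hydroboration puts boron on C11, and B-alkyl Suzuki–Miyaura coupling with the α-iodoenone forms C9–C11 without touching enone or ketal.

Step 3
Reactants: 5 2-[2-(2-methyl-1,3-dioxolan-2-yl)ethyl]cyclohex-2-en-1-one; 6 acetylene
Product: 7 (1R,6S)-1-[2-(2-methyl-1,3-dioxolan-2-yl)ethyl]bicyclo[4.2.0]oct-7-en-2-one
Conditions: HC≡CH (saturated solution, slow stream), B-(2,4,6-trifluorophenyl)oxazaborolidine from α,α-bis(3,5-dimethylphenyl)prolinol·AlBr3 (50 mol %), CH2Cl2, −75 °C, hν (λ = 366 nm)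
Reagents that add atoms: none
Why: Proposed new method: the Lewis acid binds the enone carbonyl and shifts its ππ* absorption so that 366 nm light excites mainly the complex, whose triplet adds to acetylene at C8 to give a 1,4-diradical (α-keto radical at C9, vinyl radical at C20) that closes after intersystem crossing, forming C8–C17 and C9–C20; the closest known reactions are the uncatalysed enone–alkyne [2+2] photocycloaddition and the oxazaborolidine–AlBr3-catalysed enantioselective enone–alkene [2+2] photocycloaddition. The four-membered ring closes by recombination of the diradical, not by a polar or chain cyclisation. A trans-fused bicyclo[4.2.0]oct-7-ene is prohibitively strained (unlike the cyclobutanes from alkenes, which can be trans-fused), so C17 and C20 must end on one face and the chain on the other, which fixes C8 relative to C9. The absolute configuration is set in the first bond formation: the catalyst has to shield the face that is Si at both enone carbons so that acetylene adds to the Re face, and which prolinol antipode does this for an α-alkyl enone must be found in a pilot run, both being accessible. Acetylene is symmetric, so no regiochemistry arises, and the 2-alkyl group slows enone dimerisation. The step needs selective excitation of the complex (long wavelength, low temperature, irradiation stopped before the β,γ-unsaturated ketone product undergoes 1,3-acyl shift) and a Lewis acid that stays on the enone, for which the hindered 2,2-disubstituted dioxolane is the least basic common ketone mask.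

Step 4
Reactants: 7 (1R,6S)-1-[2-(2-methyl-1,3-dioxolan-2-yl)ethyl]bicyclo[4.2.0]oct-7-en-2-one
Product: 8 (1R,2RS,6S)-1-[2-(2-methyl-1,3-dioxolan-2-yl)ethyl]bicyclo[4.2.0]oct-7-en-2-ol
Conditions: NaBH4, MeOH, 0 °C
Reagents that add atoms: none
Why: Borohydride 1,2-reduction; C10 is made sp3 on purpose so that it is not reduced in an uncontrolled way in step 6 and cannot take part in a 1,2-acyl shift of the C20 radical in step 8. Its configuration is irrelevant because step 10 restores the ketone.

Step 5
Reactants: 8 (1R,2RS,6S)-1-[2-(2-methyl-1,3-dioxolan-2-yl)ethyl]bicyclo[4.2.0]oct-7-en-2-ol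
Product: 9 (1R,2RS,6S)-2-(benzyloxy)-1-[2-(2-methyl-1,3-dioxolan-2-yl)ethyl]bicyclo[4.2.0]oct-7-ene
Conditions: NaH, BnBr, Bu4NI (cat.), DMF, 0 → 23 °C
Reagents that add atoms: benzyl bromide, BrCc1ccccc1
Why: Williamson etherification; a benzyl ether survives brief ozonolysis, borohydride, iodination and tin hydride, cannot migrate to the neighbouring hydroxyls as an acyl group could, and is removed under neutral conditions.

Step 6
Reactants: 9 (1R,2RS,6S)-2-(benzyloxy)-1-[2-(2-methyl-1,3-dioxolan-2-yl)ethyl]bicyclo[4.2.0]oct-7-ene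
Product: 11 [(1R,2S,3RS)-3-(benzyloxy)-2-(hydroxymethyl)-2-[2-(2-methyl-1,3-dioxolan-2-yl)ethyl]cyclohexyl]methanol, via ozonide 10 (not isolated)
Conditions: O3, CH2Cl2, −78 °C (Sudan Red 7B as end-point indicator); then MeOH, NaBH4, −78 → 23 °C
Reagents that add atoms: ozone, [O-][O+]=O
Why: Ozonolysis of the strained cyclobutene, the only alkene present, cuts C17–C20, and reductive work-up turns both ends into primary alcohols; C8 and C9 are not touched.

Step 7
Reactants: 11 [(1R,2S,3RS)-3-(benzyloxy)-2-(hydroxymethyl)-2-[2-(2-methyl-1,3-dioxolan-2-yl)ethyl]cyclohexyl]methanol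
Product: 12 benzyl (1RS,2R,3R)-2,3-bis(iodomethyl)-2-[2-(2-methyl-1,3-dioxolan-2-yl)ethyl]cyclohexyl ether
Conditions: PPh3, I2, imidazole (excess, preformed), toluene, 80 °C, diol added last
Reagents that add atoms: iodine, II
Why: Appel-type iodination through alkoxyphosphonium salts; adding the diol to an excess of reagent activates both hydroxyls before one can displace the other to a tetrahydrofuran, and heating is needed for the neopentyl carbon C20.

Step 8
Reactants: 12 benzyl (1RS,2R,3R)-2,3-bis(iodomethyl)-2-[2-(2-methyl-1,3-dioxolan-2-yl)ethyl]cyclohexyl ether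
Product: 13 benzyl (1RS,2S,3R)-2,3-dimethyl-2-[2-(2-methyl-1,3-dioxolan-2-yl)ethyl]cyclohexyl ether
Conditions: Bu3SnH, AIBN (cat.), toluene, 85 °C
Reagents that add atoms: none
Why: Radical chain dehalogenation; the primary radicals at C17 and C20 take hydrogen from the stannane, hindrance at the neopentyl carbon does not matter, and with C10 sp3 there is no adjacent π bond for a 1,2-shift.

Step 9
Reactants: 13 benzyl (1RS,2S,3R)-2,3-dimethyl-2-[2-(2-methyl-1,3-dioxolan-2-yl)ethyl]cyclohexyl ether
Product: 14 (1RS,2S,3R)-2,3-dimethyl-2-[2-(2-methyl-1,3-dioxolan-2-yl)ethyl]cyclohexan-1-ol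
Conditions: H2 (1 atm), Pd(OH)2/C, EtOAc, 23 °C
Reagents that add atoms: none
Why: Hydrogenolysis of the benzyl ether under neutral conditions; 13 has no alkene and the ketal is stable.

Step 10
Reactants: 14 (1RS,2S,3R)-2,3-dimethyl-2-[2-(2-methyl-1,3-dioxolan-2-yl)ethyl]cyclohexan-1-ol
Product: 15 (2S,3R)-2,3-dimethyl-2-[2-(2-methyl-1,3-dioxolan-2-yl)ethyl]cyclohexan-1-one
Conditions: Dess–Martin periodinane, NaHCO3, CH2Cl2, 23 °C
Reagents that add atoms: none
Why: Dess–Martin oxidation of the hindered secondary alcohol; both C10 epimers converge, and the quaternary C9 cannot epimerise.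

Step 11
Reactants: 15 (2S,3R)-2,3-dimethyl-2-[2-(2-methyl-1,3-dioxolan-2-yl)ethyl]cyclohexan-1-one
Product: 17 (5R,6S)-5,6-dimethyl-6-[2-(2-methyl-1,3-dioxolan-2-yl)ethyl]cyclohex-1-en-1-yl trifluoromethanesulfonate, via potassium enolate 16 (not isolated)
Conditions: KN(SiMe3)2, THF, −78 °C; then PhNTf2, −78 → 0 °C
Reagents that add atoms: N-phenylbis(trifluoromethanesulfonimide), O=S(=O)(N(c1ccccc1)S(=O)(=O)C(F)(F)F)C(F)(F)F
Why: Only C5 carries α-hydrogens, so enolisation and O-sulfonylation give a single enol triflate with the alkene at C10=C5.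

Step 12
Reactants: 17 (5R,6S)-5,6-dimethyl-6-[2-(2-methyl-1,3-dioxolan-2-yl)ethyl]cyclohex-1-en-1-yl trifluoromethanesulfonate
Product: 18 (5R,6S)-5,6-dimethyl-6-[2-(2-methyl-1,3-dioxolan-2-yl)ethyl]cyclohex-1-ene-1-carbaldehyde
Conditions: Pd(PPh3)4 (5 mol %), CO (1 atm), Bu3SnH (slow addition), LiCl, THF, 50 °C
Reagents that add atoms: carbon monoxide, [C-]#[O+]
Why: Palladium-catalysed reductive carbonylation (oxidative addition, CO insertion, hydride transfer from the stannane) adds C1 as the aldehyde; slow addition of the hydride suppresses direct reduction of the triflate.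

Step 13
Reactants: 18 (5R,6S)-5,6-dimethyl-6-[2-(2-methyl-1,3-dioxolan-2-yl)ethyl]cyclohex-1-ene-1-carbaldehyde
Product: 20 (1R)-1-[(5R,6S)-5,6-dimethyl-6-[2-(2-methyl-1,3-dioxolan-2-yl)ethyl]cyclohex-1-en-1-yl]but-3-en-1-ol, via borinic ester 19 (not isolated)
Conditions: B-allyldiisopinocampheylborane from (−)-α-pinene, Et2O, −78 °C; then NaOH, H2O2, 0 → 23 °C
Reagents that add atoms: B-allylbis[(1S,2R,3S,5S)-isopinocampheyl]borane, C=CCB([C@H]1C[C@H]2C[C@@H]([C@@H]1C)C2(C)C)[C@H]1C[C@H]2C[C@@H]([C@@H]1C)C2(C)C
Why: Brown allylboration through a chair Zimmerman–Traxler transition state; the isopinocampheyl groups from (−)-α-pinene send allyl to the Re face of the aldehyde and set C1 as R, the configuration step 17 requires. Reagent control is expected to outweigh the bias of the C9 centre.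

Step 14
Reactants: 20 (1R)-1-[(5R,6S)-5,6-dimethyl-6-[2-(2-methyl-1,3-dioxolan-2-yl)ethyl]cyclohex-1-en-1-yl]but-3-en-1-ol
Product: 21 (1R)-1-[(5R,6S)-5,6-dimethyl-6-[2-(2-methyl-1,3-dioxolan-2-yl)ethyl]cyclohex-1-en-1-yl]but-3-en-1-yl 2-methylprop-2-enoate
Conditions: CH2=C(CH3)COCl, Et3N, DMAP (cat.), CH2Cl2, 0 °C
Reagents that add atoms: methacryloyl chloride, CC(=C)C(Cl)=O
Why: Acylation of the secondary alcohol under nucleophilic catalysis brings in C4, C18 and C19; C1 is not affected.

Step 15
Reactants: 21 (1R)-1-[(5R,6S)-5,6-dimethyl-6-[2-(2-methyl-1,3-dioxolan-2-yl)ethyl]cyclohex-1-en-1-yl]but-3-en-1-yl 2-methylprop-2-enoate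
Product: 22 (6R)-6-[(5R,6S)-5,6-dimethyl-6-[2-(2-methyl-1,3-dioxolan-2-yl)ethyl]cyclohex-1-en-1-yl]-3-methyl-5,6-dihydro-2H-pyran-2-one
Conditions: second-generation Grubbs catalyst (H2IMes)(PCy3)Cl2Ru=CHPh (5 mol %), CH2Cl2, 40 °C
Reagents that add atoms: none
Why: Ring-closing metathesis between the terminal vinyl group and the methacrylate alkene closes the six-membered unsaturated lactone at C3=C4; the trisubstituted C10=C5 alkene is too hindered to take part.

Step 16
Reactants: 22 (6R)-6-[(5R,6S)-5,6-dimethyl-6-[2-(2-methyl-1,3-dioxolan-2-yl)ethyl]cyclohex-1-en-1-yl]-3-methyl-5,6-dihydro-2H-pyran-2-one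
Product: 24 (3RS,6R)-6-[(5R,6S)-5,6-dimethyl-6-[2-(2-methyl-1,3-dioxolan-2-yl)ethyl]cyclohex-1-en-1-yl]-3-methyloxan-2-one, via lithium enolate 23 (not isolated)
Conditions: LiBH(s-Bu)3, THF, −78 °C; then aq. NH4Cl
Reagents that add atoms: none
Why: Conjugate (1,4) reduction of the unsaturated lactone by the bulky hydride at the unsubstituted β-carbon C3, then protonation of the enolate; the C4 configuration does not matter because C4 is trigonal again in step 17.

Step 17
Reactants: 24 (3RS,6R)-6-[(5R,6S)-5,6-dimethyl-6-[2-(2-methyl-1,3-dioxolan-2-yl)ethyl]cyclohex-1-en-1-yl]-3-methyloxan-2-one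
Product: 27 (1S,5S,6R,8aR)-1,5,6-trimethyl-5-(3-oxobutyl)-1,2,3,5,6,7,8,8a-octahydronaphthalene-1-carboxylic acid, via silyl ketene acetal 25 (not isolated), via silyl ester 26 (not isolated)
Conditions: KN(SiMe3)2, t-BuMe2SiCl, THF, −78 °C; then toluene, 110 °C; then 1 M HCl, THF, 23 °C
Reagents that add atoms: water, O
Why: Lactone-enolate (Ireland–)Claisen rearrangement: the cyclic silyl ketene acetal can reach C5 only through a boat-like, bicyclo[2.2.2]octane-shaped transition state, so C4–C5 forms on the alkene face from which the C1–O bond departs (the face of the C9 chain), which sets 5R, and the carboxyl carbon stays on that face of the new ring while the methyl points away, which sets 4S. The alkene moves to C1=C10, and the acidic work-up cleaves the silyl ester and the ketal.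

Step 18
Reactants: 27 (1S,5S,6R,8aR)-1,5,6-trimethyl-5-(3-oxobutyl)-1,2,3,5,6,7,8,8a-octahydronaphthalene-1-carboxylic acid
Product: 28 methyl (1S,5S,6R,8aR)-1,5,6-trimethyl-5-(3-oxobutyl)-1,2,3,5,6,7,8,8a-octahydronaphthalene-1-carboxylate
Conditions: MeI, K2CO3, DMF, 23 °C
Reagents that add atoms: iodomethane, CI
Why: SN2 O-alkylation of the carboxylate, which does not depend on access to the hindered carbonyl carbon.

Step 19
Reactants: 28 methyl (1S,5S,6R,8aR)-1,5,6-trimethyl-5-(3-oxobutyl)-1,2,3,5,6,7,8,8a-octahydronaphthalene-1-carboxylate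
Product: 29 methyl (1S,5S,6R,8aR)-5-[(3E)-5-ethoxy-3-methyl-5-oxopent-3-en-1-yl]-1,5,6-trimethyl-1,2,3,5,6,7,8,8a-octahydronaphthalene-1-carboxylate
Conditions: NaH, (EtO)2P(O)CH2CO2Et, THF, 0 → 50 °C; E isomer separated by chromatography
Reagents that add atoms: triethyl phosphonoacetate, CCOC(=O)CP(=O)(OCC)OCC
Why: Horner–Wadsworth–Emmons olefination of the methyl ketone adds C14 and C15 and favours the E enoate (larger chain trans to the ester); the minor Z isomer is removed. The non-enolisable, hindered C19 ester is inert.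

Step 20
Reactants: 29 methyl (1S,5S,6R,8aR)-5-[(3E)-5-ethoxy-3-methyl-5-oxopent-3-en-1-yl]-1,5,6-trimethyl-1,2,3,5,6,7,8,8a-octahydronaphthalene-1-carboxylate
Product: 30 methyl (1S,5S,6R,8aR)-5-[(3E)-5-hydroxy-3-methylpent-3-en-1-yl]-1,5,6-trimethyl-1,2,3,5,6,7,8,8a-octahydronaphthalene-1-carboxylate
Conditions: (i-Bu)2AlH (2.2 equiv), CH2Cl2, −78 °C; aq. potassium sodium tartrate
Reagents that add atoms: none
Why: Hydride reduction of the unhindered conjugated ethyl ester to the allylic alcohol; the C19 ester on a quaternary carbon reacts much more slowly at −78 °C, so a limited amount of reagent leaves it intact.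

Step 21
Reactants: 30 methyl (1S,5S,6R,8aR)-5-[(3E)-5-hydroxy-3-methylpent-3-en-1-yl]-1,5,6-trimethyl-1,2,3,5,6,7,8,8a-octahydronaphthalene-1-carboxylate
Product: 31 methyl (1S,5S,6R,8aR)-5-{2-[(2S,3S)-3-(hydroxymethyl)-2-methyloxiran-2-yl]ethyl}-1,5,6-trimethyl-1,2,3,5,6,7,8,8a-octahydronaphthalene-1-carboxylate
Conditions: Ti(Oi-Pr)4 (10 mol %), L-(+)-diethyl tartrate (12 mol %), t-BuOOH, 4 Å molecular sieves, CH2Cl2, −20 °C
Reagents that add atoms: tert-butyl hydroperoxide, CC(C)(C)OO
Why: Sharpless asymmetric epoxidation; only the allylic alcohol binds titanium, so C1=C10 is untouched, and L-(+)-tartrate delivers oxygen to the face of the E alkene that gives the (13S,14S) epoxide, the sense known for E-3-methylalk-2-en-1-ols such as geraniol.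

## Compound list

1 | cyclohex-2-en-1-one | O=C1C=CCCC1 | starting material
2 | 2-iodocyclohex-2-en-1-one | O=C1CCCC=C1I | intermediate
3 | 2-methyl-2-vinyl-1,3-dioxolane | C=CC1(C)OCCO1 | starting material
4 | 9-[2-(2-methyl-1,3-dioxolan-2-yl)ethyl]-9-borabicyclo[3.3.1]nonane | CC1(CCB2C3CCCC2CCC3)OCCO1 | intermediate (not isolated)
5 | 2-[2-(2-methyl-1,3-dioxolan-2-yl)ethyl]cyclohex-2-en-1-one | O=C1CCCC=C1CCC1(C)OCCO1 | intermediate
6 | acetylene | C#C | starting material
7 | (1R,6S)-1-[2-(2-methyl-1,3-dioxolan-2-yl)ethyl]bicyclo[4.2.0]oct-7-en-2-one | O=C1CCC[C@H]2C=C[C@@]12CCC1(C)OCCO1 | intermediate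
8 | (1R,2RS,6S)-1-[2-(2-methyl-1,3-dioxolan-2-yl)ethyl]bicyclo[4.2.0]oct-7-en-2-ol | OC1CCC[C@H]2C=C[C@@]12CCC1(C)OCCO1 | intermediate
9 | (1R,2RS,6S)-2-(benzyloxy)-1-[2-(2-methyl-1,3-dioxolan-2-yl)ethyl]bicyclo[4.2.0]oct-7-ene | c1ccccc1COC1CCC[C@H]2C=C[C@@]12CCC1(C)OCCO1 | intermediate
10 | secondary ozonide of 9 (C17 and C20 joined by an –O– and an –O–O– bridge; 2,3,7-trioxabicyclo[2.2.1]heptane fused to ring B at C8–C9) | c1ccccc1COC1CCC[C@H]2C3OOC(O3)[C@@]12CCC1(C)OCCO1 | intermediate (not isolated)
11 | [(1R,2S,3RS)-3-(benzyloxy)-2-(hydroxymethyl)-2-[2-(2-methyl-1,3-dioxolan-2-yl)ethyl]cyclohexyl]methanol | c1ccccc1COC1CCC[C@@H](CO)[C@]1(CO)CCC1(C)OCCO1 | intermediate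
12 | benzyl (1RS,2R,3R)-2,3-bis(iodomethyl)-2-[2-(2-methyl-1,3-dioxolan-2-yl)ethyl]cyclohexyl ether | c1ccccc1COC1CCC[C@@H](CI)[C@]1(CI)CCC1(C)OCCO1 | intermediate
13 | benzyl (1RS,2S,3R)-2,3-dimethyl-2-[2-(2-methyl-1,3-dioxolan-2-yl)ethyl]cyclohexyl ether | c1ccccc1COC1CCC[C@@H](C)[C@]1(C)CCC1(C)OCCO1 | intermediate
14 | (1RS,2S,3R)-2,3-dimethyl-2-[2-(2-methyl-1,3-dioxolan-2-yl)ethyl]cyclohexan-1-ol | OC1CCC[C@@H](C)[C@]1(C)CCC1(C)OCCO1 | intermediate
15 | (2S,3R)-2,3-dimethyl-2-[2-(2-methyl-1,3-dioxolan-2-yl)ethyl]cyclohexan-1-one | O=C1CCC[C@@H](C)[C@]1(C)CCC1(C)OCCO1 | intermediate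
16 | potassium (5R,6S)-5,6-dimethyl-6-[2-(2-methyl-1,3-dioxolan-2-yl)ethyl]cyclohex-1-en-1-olate | [K+].[O-]C1=CCC[C@@H](C)[C@]1(C)CCC1(C)OCCO1 | intermediate (not isolated)
17 | (5R,6S)-5,6-dimethyl-6-[2-(2-methyl-1,3-dioxolan-2-yl)ethyl]cyclohex-1-en-1-yl trifluoromethanesulfonate | O=S(=O)(OC1=CCC[C@@H](C)[C@]1(C)CCC1(C)OCCO1)C(F)(F)F | intermediate
18 | (5R,6S)-5,6-dimethyl-6-[2-(2-methyl-1,3-dioxolan-2-yl)ethyl]cyclohex-1-ene-1-carbaldehyde | O=CC1=CCC[C@@H](C)[C@]1(C)CCC1(C)OCCO1 | intermediate
19 | (1R)-1-[(5R,6S)-5,6-dimethyl-6-[2-(2-methyl-1,3-dioxolan-2-yl)ethyl]cyclohex-1-en-1-yl]but-3-en-1-yl bis[(1S,2R,3S,5S)-isopinocampheyl]borinate | C=CC[C@@H](OB([C@H]1C[C@H]2C[C@@H]([C@@H]1C)C2(C)C)[C@H]1C[C@H]2C[C@@H]([C@@H]1C)C2(C)C)C1=CCC[C@@H](C)[C@]1(C)CCC1(C)OCCO1 | intermediate (not isolated)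
20 | (1R)-1-[(5R,6S)-5,6-dimethyl-6-[2-(2-methyl-1,3-dioxolan-2-yl)ethyl]cyclohex-1-en-1-yl]but-3-en-1-ol | C=CC[C@@H](O)C1=CCC[C@@H](C)[C@]1(C)CCC1(C)OCCO1 | intermediate
21 | (1R)-1-[(5R,6S)-5,6-dimethyl-6-[2-(2-methyl-1,3-dioxolan-2-yl)ethyl]cyclohex-1-en-1-yl]but-3-en-1-yl 2-methylprop-2-enoate | C=CC[C@@H](OC(=O)C(C)=C)C1=CCC[C@@H](C)[C@]1(C)CCC1(C)OCCO1 | intermediate
22 | (6R)-6-[(5R,6S)-5,6-dimethyl-6-[2-(2-methyl-1,3-dioxolan-2-yl)ethyl]cyclohex-1-en-1-yl]-3-methyl-5,6-dihydro-2H-pyran-2-one | CC1=CC[C@@H](OC1=O)C1=CCC[C@@H](C)[C@]1(C)CCC1(C)OCCO1 | intermediate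
23 | lithium (2R)-2-[(5R,6S)-5,6-dimethyl-6-[2-(2-methyl-1,3-dioxolan-2-yl)ethyl]cyclohex-1-en-1-yl]-5-methyl-3,4-dihydro-2H-pyran-6-olate | [Li+].CC1=C([O-])O[C@H](CC1)C1=CCC[C@@H](C)[C@]1(C)CCC1(C)OCCO1 | intermediate (not isolated)
24 | (3RS,6R)-6-[(5R,6S)-5,6-dimethyl-6-[2-(2-methyl-1,3-dioxolan-2-yl)ethyl]cyclohex-1-en-1-yl]-3-methyloxan-2-one | CC1CC[C@@H](OC1=O)C1=CCC[C@@H](C)[C@]1(C)CCC1(C)OCCO1 | intermediate
25 | tert-butyl{[(2R)-2-[(5R,6S)-5,6-dimethyl-6-[2-(2-methyl-1,3-dioxolan-2-yl)ethyl]cyclohex-1-en-1-yl]-5-methyl-3,4-dihydro-2H-pyran-6-yl]oxy}dimethylsilane | CC1=C(O[Si](C)(C)C(C)(C)C)O[C@H](CC1)C1=CCC[C@@H](C)[C@]1(C)CCC1(C)OCCO1 | intermediate (not isolated)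
26 | tert-butyldimethylsilyl (1S,5S,6R,8aR)-1,5,6-trimethyl-5-[2-(2-methyl-1,3-dioxolan-2-yl)ethyl]-1,2,3,5,6,7,8,8a-octahydronaphthalene-1-carboxylate | CC(C)(C)[Si](C)(C)OC(=O)[C@@]1(C)CCC=C2[C@H]1CC[C@@H](C)[C@]2(C)CCC1(C)OCCO1 | intermediate (not isolated)
27 | (1S,5S,6R,8aR)-1,5,6-trimethyl-5-(3-oxobutyl)-1,2,3,5,6,7,8,8a-octahydronaphthalene-1-carboxylic acid | OC(=O)[C@@]1(C)CCC=C2[C@H]1CC[C@@H](C)[C@]2(C)CCC(C)=O | intermediate
28 | methyl (1S,5S,6R,8aR)-1,5,6-trimethyl-5-(3-oxobutyl)-1,2,3,5,6,7,8,8a-octahydronaphthalene-1-carboxylate | COC(=O)[C@@]1(C)CCC=C2[C@H]1CC[C@@H](C)[C@]2(C)CCC(C)=O | intermediate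
29 | methyl (1S,5S,6R,8aR)-5-[(3E)-5-ethoxy-3-methyl-5-oxopent-3-en-1-yl]-1,5,6-trimethyl-1,2,3,5,6,7,8,8a-octahydronaphthalene-1-carboxylate | COC(=O)[C@@]1(C)CCC=C2[C@H]1CC[C@@H](C)[C@]2(C)CC/C(C)=C/C(=O)OCC | intermediate
30 | methyl (1S,5S,6R,8aR)-5-[(3E)-5-hydroxy-3-methylpent-3-en-1-yl]-1,5,6-trimethyl-1,2,3,5,6,7,8,8a-octahydronaphthalene-1-carboxylate | COC(=O)[C@@]1(C)CCC=C2[C@H]1CC[C@@H](C)[C@]2(C)CC/C(C)=C/CO | intermediate
31 | methyl (1S,5S,6R,8aR)-5-{2-[(2S,3S)-3-(hydroxymethyl)-2-methyloxiran-2-yl]ethyl}-1,5,6-trimethyl-1,2,3,5,6,7,8,8a-octahydronaphthalene-1-carboxylate | COC(=O)[C@@]1(C)CCC=C2[C@H]1CC[C@@H](C)[C@]2(C)CC[C@]1(C)O[C@H]1CO | target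

## Step count and risk

Total: 21 steps. Longest linear sequence: 21 steps (from 1; compounds 3 and 6 enter as bought materials).

**Step 3 (key step, proposed new method).**
- Most likely failure: poor enantiofacial discrimination, because the chiral Lewis acid is partly held by the ketal oxygens or binds the α-substituted enone in more than one geometry. Two further loss channels are slow capture of the triplet by acetylene, which lets the enone dimerise, and secondary photoisomerisation of the β,γ-unsaturated ketone product.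
- Fallback (known chemistry): set out from 5 and irradiate it with acetylene without Lewis acid (λ = 350 nm, CH2Cl2, −40 °C) to the racemic ketone F1. Reduce F1 with (S)-2-methyl-CBS-oxazaborolidine (cat.) and BH3·SMe2. The reagent delivers hydride to the same local face of the carbonyl in both enantiomers, so they become diastereomeric alcohols: the (1R,2R,6S) epimer of 8 and the alcohol F2 from the unwanted enantiomer. Chromatography separates them, and the former returns to the route at 8.

**Step 7.**
- Most likely failure: ring closure of a half-activated diol to a tetrahydrofuran, or stalled or rearranging substitution at the neopentyl carbon C20, where SN2 displacement is slow.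
- Fallback: set out from 11 and convert both hydroxyls into the bis(S-methyl xanthate) F3 (NaH, CS2, MeI). Reduce F3 with Bu3SnH and AIBN in refluxing toluene (Barton–McCombie deoxygenation). This needs no substitution at C20 and returns to the route at 13.

**Step 13.**
- Most likely failure: insufficient reagent control at the hindered, α-branched enal (a mismatched pairing with the C9 centre). The resulting C1 epimer would be carried into the wrong C4/C5 pair in step 17.
- Fallback: set out from 18 and add (3-methylbut-3-en-1-yl)magnesium bromide to give the dienol F4. Oxidise it with Dess–Martin periodinane to the enone F5 and reduce that with (S)-2-methyl-CBS-oxazaborolidine and BH3·SMe2 (alkenyl as the large group) to the (1R) alcohol F6. Hydroborate the 1,1-disubstituted alkene with 9-BBN and oxidise (NaOH, H2O2) to the diol F7, then close the lactone oxidatively with TEMPO and PhI(OAc)2. This returns to the route at 24 and sets C1 by ketone reduction instead of allylation.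

**Step 17.**
- Most likely failure: the boat-shaped rearrangement may be slower than decomposition of the cyclic ketene acetal on heating (desilylation or C-silylation), so the lactone is recovered or lost.
- Fallback: set out from 17 and couple it with tributyl(vinyl)stannane (Pd(PPh3)4, LiCl; Stille coupling) to the diene F8. Heat F8 with methyl methacrylate (Diels–Alder reaction), which builds ring A directly as the ester F9. The facial and endo/exo preferences of this cycloaddition are not secured, so F9 would have to be separated from isomers. Hydrolyse the ketal (pyridinium p-toluenesulfonate, aqueous acetone) to return to the route at 28.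

**Step 20.**
- Most likely failure: partial reduction of the C19 methyl ester alongside the enoate if the rate difference is smaller than expected.
- Fallback: set out from 27 and carry out the olefination on the free acid (NaH, 2.2 equiv, triethyl phosphonoacetate) to the enoate acid F10. Reduce F10 with (i-Bu)2AlH at −78 °C, where the aluminium carboxylate is inert, to the hydroxy acid F11. Methylate the carboxylate (MeI, K2CO3, DMF) to return to the route at 30.

## Further compounds

F1 | step 3 | racemic 1-[2-(2-methyl-1,3-dioxolan-2-yl)ethyl]bicyclo[4.2.0]oct-7-en-2-one (cis-fused; both enantiomers) | O=C1CCC[C@H]2C=C[C@@]12CCC1(C)OCCO1.O=C1CCC[C@@H]2C=C[C@]12CCC1(C)OCCO1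
F2 | step 3 | (1S,2R,6R)-1-[2-(2-methyl-1,3-dioxolan-2-yl)ethyl]bicyclo[4.2.0]oct-7-en-2-ol | O[C@@H]1CCC[C@@H]2C=C[C@]12CCC1(C)OCCO1
F3 | step 7 | bis(S-methyl xanthate) of diol 11 | c1ccccc1COC1CCC[C@@H](COC(=S)SC)[C@]1(COC(=S)SC)CCC1(C)OCCO1
F4 | step 13 | (1RS)-1-[(5R,6S)-5,6-dimethyl-6-[2-(2-methyl-1,3-dioxolan-2-yl)ethyl]cyclohex-1-en-1-yl]-4-methylpent-4-en-1-ol | C=C(C)CCC(O)C1=CCC[C@@H](C)[C@]1(C)CCC1(C)OCCO1
F5 | step 13 | 1-[(5R,6S)-5,6-dimethyl-6-[2-(2-methyl-1,3-dioxolan-2-yl)ethyl]cyclohex-1-en-1-yl]-4-methylpent-4-en-1-one | C=C(C)CCC(=O)C1=CCC[C@@H](C)[C@]1(C)CCC1(C)OCCO1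
F6 | step 13 | (1R)-1-[(5R,6S)-5,6-dimethyl-6-[2-(2-methyl-1,3-dioxolan-2-yl)ethyl]cyclohex-1-en-1-yl]-4-methylpent-4-en-1-ol | C=C(C)CC[C@@H](O)C1=CCC[C@@H](C)[C@]1(C)CCC1(C)OCCO1
F7 | step 13 | (1R,4RS)-1-[(5R,6S)-5,6-dimethyl-6-[2-(2-methyl-1,3-dioxolan-2-yl)ethyl]cyclohex-1-en-1-yl]-4-methylpentane-1,5-diol | OCC(C)CC[C@@H](O)C1=CCC[C@@H](C)[C@]1(C)CCC1(C)OCCO1
F8 | step 17 | 2-{2-[(1S,6R)-2-ethenyl-1,6-dimethylcyclohex-2-en-1-yl]ethyl}-2-methyl-1,3-dioxolane | C=CC1=CCC[C@@H](C)[C@]1(C)CCC1(C)OCCO1
F9 | step 17 | methyl (1S,5S,6R,8aR)-1,5,6-trimethyl-5-[2-(2-methyl-1,3-dioxolan-2-yl)ethyl]-1,2,3,5,6,7,8,8a-octahydronaphthalene-1-carboxylate | COC(=O)[C@@]1(C)CCC=C2[C@H]1CC[C@@H](C)[C@]2(C)CCC1(C)OCCO1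
F10 | step 20 | (1S,5S,6R,8aR)-5-[(3E)-5-ethoxy-3-methyl-5-oxopent-3-en-1-yl]-1,5,6-trimethyl-1,2,3,5,6,7,8,8a-octahydronaphthalene-1-carboxylic acid | OC(=O)[C@@]1(C)CCC=C2[C@H]1CC[C@@H](C)[C@]2(C)CC/C(C)=C/C(=O)OCC
F11 | step 20 | (1S,5S,6R,8aR)-5-[(3E)-5-hydroxy-3-methylpent-3-en-1-yl]-1,5,6-trimethyl-1,2,3,5,6,7,8,8a-octahydronaphthalene-1-carboxylic acid | OC(=O)[C@@]1(C)CCC=C2[C@H]1CC[C@@H](C)[C@]2(C)CC/C(C)=C/CO
A1 | alternative 1 | methyl 2-methyl-3-oxobutanoate | CC(=O)C(C)C(=O)OC
A2 | alternative 1 | (E)-but-2-enal | C/C=C/C=O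
A3 | alternative 1 | methyl (1S,6R)-1,6-dimethyl-2-oxocyclohex-3-ene-1-carboxylate | O=C1C=CC[C@@H](C)[C@]1(C)C(=O)OC
A4 | alternative 2 | (3RS,6R)-6-[(5R,6S)-6-[(3E)-5-(tert-butyldimethylsilyloxy)-3-methylpent-3-en-1-yl]-5,6-dimethylcyclohex-1-en-1-yl]-3-methyloxan-2-one | CC1CC[C@@H](OC1=O)C1=CCC[C@@H](C)[C@]1(C)CC/C(C)=C/CO[Si](C)(C)C(C)(C)C
A5 | alternative 2 | (1S,5S,6R,8aR)-5-[(3E)-5-(tert-butyldimethylsilyloxy)-3-methylpent-3-en-1-yl]-1,5,6-trimethyl-1,2,3,5,6,7,8,8a-octahydronaphthalene-1-carboxylic acid | OC(=O)[C@@]1(C)CCC=C2[C@H]1CC[C@@H](C)[C@]2(C)CC/C(C)=C/CO[Si](C)(C)C(C)(C)C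
A6 | alternative 3 | methyl ester with a C1 hydroxyl and a tetrasubstituted C9=C10 alkene (ketal chain on C9) | COC(=O)[C@@]1(C)CC[C@H](O)C2=C(CCC3(C)OCCO3)[C@H](C)CC[C@@H]12
A7 | alternative 3 | cyclopropane-fused alcohol with C20 bridging C9 and C10 | COC(=O)[C@@]1(C)CC[C@H](O)[C@@]23C[C@]2(CCC2(C)OCCO2)[C@H](C)CC[C@@H]13
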